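**Plan** (labdane numbering; ring A = C1–C5/C10, ring B = C5–C10)
- Cuts: the O15 acetate; C4–C18 and C4–C19 back to a C4 ketone; C8=C9 (ring B) by ring-closing metathesis; C5–C6 (Michael) and C9–C10 (conjugate addition) back to 3-methylcyclohexenone.
- Enabling feature: C8=C9 is the only ring olefin and is tetrasubstituted, with exocyclic C17 on C8 and C11 on C9. Ring B can therefore be closed there from two methylidene arms on C5 and C10 of a ring A cyclohexanone.
- Forward: C11–C16 chain from geranyl acetate → alkenylalane joined to ring A at C9–C10 → C5 arm → ring B by metathesis → C4 homologation and methylation → O15 acetate and C19 acid.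
- Stereochemistry: C10 from catalyst-controlled conjugate addition; C5 by equilibration to the trans fusion after ring closure; C4 by α-face methylation opposite the C10 methyl; 13E from geranyl acetate.

Key step: step 8

Assumption: the trans-fused 8-en-4-one is taken to be the more stable C5 epimer (reasoning in step 8), so C5 is left uncontrolled in steps 6 and 7 and compounds 12–14 are C5-epimer mixtures. Cis material left after step 8 would be separated and re-equilibrated.

**Step 1**
Reactants: 1 geranyl acetate
Product: 2 (2E)-5-(3,3-dimethyloxiran-2-yl)-3-methylpent-2-en-1-yl acetate (racemic at the oxirane carbon)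
Conditions: mCPBA, CH2Cl2, 0 °C
Reagents that add atoms: 3-chloroperoxybenzoic acid, OOC(=O)c1cccc(Cl)c1
Why: Prilezhaev epoxidation should occur at the electron-rich C6=C7 olefin because the C2=C3 olefin is deactivated by the allylic acetate; the oxirane stereocentre is racemic and is lost in step 2.

**Step 2**
Reactants: 2 epoxy acetate
Product: 3 (2E)-3-methyl-6-oxohex-2-en-1-yl acetate
Conditions: H5IO6, THF–H2O, 0 → 23 °C
Reagents that add atoms: none
Why: Periodic acid opens the oxirane to the vicinal diol and cleaves it (Malaprade-type glycol cleavage), leaving the aldehyde without touching the allylic acetate or the E olefin.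

**Step 3**
Reactants: 3 aldehyde acetate
Product: 5 (2E)-3-methylhept-2-en-6-yn-1-ol, via enyne acetate 4 (not isolated)
Conditions: MeC(O)C(N2)P(O)(OMe)2, K2CO3, MeOH, 0 → 23 °C
Reagents that add atoms: dimethyl (1-diazo-2-oxopropyl)phosphonate, CC(=O)C(=[N+]=[N-])P(=O)(OC)OC
Why: Seyferth–Gilbert homologation in the Ohira–Bestmann form turns the enolisable aldehyde into the terminal alkyne, and the same K2CO3–MeOH medium transesterifies the allylic acetate.

**Step 4**
Reactants: 5 enynol
Product: 6 tert-butyl{[(2E)-3-methylhept-2-en-6-yn-1-yl]oxy}diphenylsilane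
Conditions: t-BuPh2SiCl, imidazole, CH2Cl2, 23 °C
Reagents that add atoms: tert-butyl(chloro)diphenylsilane, CC(C)(C)[Si](Cl)(c1ccccc1)c1ccccc1
Why: Standard silylation of a primary allylic alcohol; this silyl ether is chosen to survive i-Bu2AlH, Lewis acids, strong bases and the dilute acid of step 10.

**Step 5**
Reactants: 6 silyl enynol; 7 3-methylcyclohex-2-en-1-one
Product: 10 triethylsilyl enol ether (C4–O–Si, C4=C5) of (3S)-3-methyl-3-[(5E)-7-(tert-butyldiphenylsilyloxy)-5-methylhepta-1,5-dien-2-yl]cyclohexanone, via alkenylalane 8 (not isolated), via aluminium enolate 9 (not isolated)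
Conditions: 6, i-Bu2AlH, Ni(dppp)Cl2 (3 mol %), THF, 0 → 23 °C; then 7, Cu(OTf)2 (5 mol %), silver complex (from Ag2O) of enantiopure 1-(2,6-diethylphenyl)-4,5-diphenyl-3-(2-sulfonatophenyl)imidazolidin-2-ylidene (2.5 mol %, the antipode that leads to the 3S product), −30 °C; then Et3SiOTf, −78 → 0 °C
Reagents that add atoms: triethylsilyl trifluoromethanesulfonate, CC[Si](CC)(CC)OS(=O)(=O)C(F)(F)F
Why: Nickel-catalysed α-selective hydroalumination places aluminium on the internal alkyne carbon, the chiral carbene–copper catalyst transfers this 1,1-disubstituted alkenyl group to one face of the enone (catalytic asymmetric conjugate addition, C10 set as S under catalyst control), and the silyl triflate traps the aluminium enolate regiospecifically on the C5 side.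

**Step 6**
Reactants: 10 silyl enol ether; 11 but-3-en-2-one
Product: 12 (3S)-3-methyl-3-[(5E)-7-(tert-butyldiphenylsilyloxy)-5-methylhepta-1,5-dien-2-yl]-2-(3-oxobutyl)cyclohexan-1-one (mixture of epimers at ring C2 = labdane C5)
Conditions: BF3·OEt2, i-PrOH, CH2Cl2, −78 °C
Reagents that add atoms: none
Why: Mukaiyama–Michael addition of the regiodefined silyl enol ether to BF3-activated butenone forms C5–C6 at the carbon next to quaternary C10 without enolate equilibration, the alcohol taking up the silyl group; C5 forms as an epimer mixture that step 8 corrects.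

**Step 7**
Reactants: 12 diketone
Product: 13 (3S)-3-methyl-2-(3-methylbut-3-en-1-yl)-3-[(5E)-7-(tert-butyldiphenylsilyloxy)-5-methylhepta-1,5-dien-2-yl]cyclohexan-1-one (C5-epimer mixture)
Conditions: Zn, CH2Br2, TiCl4, THF, 0 °C (preformed reagent); then 12, CH2Cl2, 0 → 23 °C
Reagents that add atoms: dibromomethane, BrCBr
Why: Takai–Lombardo methylenation with the non-basic gem-dimetallic reagent should convert the unhindered methyl ketone in preference to the ring ketone shielded by C5 and C10, and avoids the intramolecular aldol a basic ylide could trigger in a 1,5-diketone.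

**Step 8**
Reactants: 13 diene ketone
Product: 15 trans-fused (5R,10S)-15-(tert-butyldiphenylsilyloxy)-18,19-dinorlabda-8,13E-dien-4-one, via ketone epimer mixture 14 (not isolated)
Conditions: RuCl2(=CH-2-i-PrOC6H4)(1,3-di-o-tolylimidazolidin-2-ylidene) (10 mol %), PhMe (0.005 M), 80 °C, Ar sparge; silica plug; then NaOMe (0.3 equiv), MeOH, 23 °C
Reagents that add atoms: none
Why: The ruthenium carbene first exchanges onto the unhindered C8 methylidene by [2+2] cycloaddition and cycloreversion, and the resulting C8 alkylidene adds across the C9 methylidene beside quaternary C10; collapse of that ruthenacyclobutane gives the C8=C9 double bond and ethene, whose removal drives the closure. The closest known reaction type is ring-closing metathesis of two 1,1-disubstituted olefins to tetrasubstituted cyclohexenes with carbene ligands carrying small N-o-tolyl groups, which leave room at the metal for the fully substituted metallacycle, including closures next to quaternary carbons. Ring B closes as a six-membered carbocycle by joining the two methylidene arms on the adjacent ring A carbons C5 and C10, and both C5 epimers of 13 can reach the ring. The metathesis creates no stereocentre: C10 is untouched, and C5 is set afterwards when NaOMe equilibrates the filtered mixture 14 through the C4 enolate to the trans-fused epimer, expected to be favoured because the cis forms must either place C6 axial on ring A or swing C11 over ring A. The selectivity needed is reaction of the two 1,1-disubstituted olefins only; the trisubstituted C13=C14 olefin is less reactive and could only close a four-membered or a large ring, and the silica plug removes ruthenium before base is added so that no hydride species can shift the olefins.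

**Step 9**
Reactants: 15 trans-fused ketone
Product: 16 15-(tert-butyldiphenylsilyloxy)-4-(methoxymethylidene)-18,19-dinorlabda-8,13E-diene (5α-H, 10β-CH3; E/Z mixture at the enol ether)
Conditions: Ph3P(CH2OMe)Cl, KN(SiMe3)2, THF, 0 → 23 °C
Reagents that add atoms: (methoxymethyl)triphenylphosphonium chloride, COC[P+](c1ccccc1)(c1ccccc1)c1ccccc1.[Cl-]
Why: Wittig methoxymethylenation adds the future C19 carbon to the C4 ketone; C5 is no longer epimerisable afterwards, and any epimerisation before olefination only leads back to the preferred trans ketone.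

**Step 10**
Reactants: 16 enol ether
Product: 17 15-(tert-butyldiphenylsilyloxy)-4-formyl-18,19-dinorlabda-8,13E-diene (5α-H, 10β-CH3; C4-epimer mixture)
Conditions: 1 M HCl, THF, 23 °C
Reagents that add atoms: water, O
Why: Acid-catalysed enol ether hydrolysis (C-protonation, hydration of the oxocarbenium ion, loss of methanol) gives the C4 aldehyde under conditions the tert-butyldiphenylsilyl ether tolerates; the C4 configuration does not matter here.

**Step 11**
Reactants: 17 aldehyde
Product: 19 (4S,5R,10S)-15-(tert-butyldiphenylsilyloxy)labda-8,13E-dien-19-al, via potassium enolate 18 (not isolated)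
Conditions: KOt-Bu, THF, 0 °C; then MeI
Reagents that add atoms: iodomethane, CI
Why: C-Methylation of the potassium enolate of an α-branched aldehyde: iodomethane approaches the exocyclic C4 enolate from the α face, away from the syn-axial C10 methyl, so the new methyl is α (C18) and the formyl group β-axial (C19), setting C4 as S; any O-methylated material is enol ether 16 and can be returned to step 10.

**Step 12**
Reactants: 19 silyloxy aldehyde
Product: 20 (4S,5R,10S)-15-hydroxylabda-8,13E-dien-19-al
Conditions: Bu4NF, THF, 23 °C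
Reagents that add atoms: none
Why: Fluoride-mediated desilylation cleaves the Si–O bond; the quaternary aldehyde cannot enolise and is unaffected.

**Step 13**
Reactants: 20 hydroxy aldehyde
Product: 21 (4S,5R,10S)-19-oxolabda-8,13E-dien-15-yl acetate
Conditions: Ac2O, pyridine, DMAP (cat.), CH2Cl2, 23 °C
Reagents that add atoms: acetic anhydride, CC(=O)OC(C)=O
Why: DMAP-catalysed acylation of the primary allylic alcohol; the neopentyl aldehyde is inert.

**Step 14**
Reactants: 21 acetoxy aldehyde
Product: 22 (4S,5R,10S)-15-acetoxylabda-8,13E-dien-19-oic acid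
Conditions: NaClO2, NaH2PO4, 2-methylbut-2-ene, t-BuOH–H2O, 23 °C
Reagents that add atoms: sodium chlorite, [Na+].[O-]Cl=O
Why: Pinnick oxidation: chlorous acid oxidises the hindered aldehyde to the acid while 2-methylbut-2-ene scavenges hypochlorous acid, so both olefins and the allylic acetate survive.

**Compound list**
1 | geranyl acetate, (2E)-3,7-dimethylocta-2,6-dien-1-yl acetate | CC(C)=CCC/C(C)=C/COC(C)=O | starting material
2 | (2E)-5-(3,3-dimethyloxiran-2-yl)-3-methylpent-2-en-1-yl acetate, racemic oxirane | CC(=O)OC/C=C(\C)CCC1OC1(C)C | intermediate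
3 | (2E)-3-methyl-6-oxohex-2-en-1-yl acetate | CC(=O)OC/C=C(\C)CCC=O | intermediate
4 | (2E)-3-methylhept-2-en-6-yn-1-yl acetate | CC(=O)OC/C=C(\C)CCC#C | intermediate
5 | (2E)-3-methylhept-2-en-6-yn-1-ol | OC/C=C(\C)CCC#C | intermediate
6 | tert-butyl{[(2E)-3-methylhept-2-en-6-yn-1-yl]oxy}diphenylsilane | CC(C)(C)[Si](c1ccccc1)(c1ccccc1)OC/C=C(\C)CCC#C | intermediate
7 | 3-methylcyclohex-2-en-1-one | CC1=CC(=O)CCC1 | starting material
8 | diisobutyl[(5E)-7-(tert-butyldiphenylsilyloxy)-5-methylhepta-1,5-dien-2-yl]alumane | CC(C)(C)[Si](c1ccccc1)(c1ccccc1)OC/C=C(\C)CCC(=C)[Al](CC(C)C)CC(C)C | intermediate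
9 | diisobutylaluminium enolate (O on C4, C4=C5) of the (3S) conjugate adduct | CC(C)C[Al](CC(C)C)OC1=C[C@@](C)(C(=C)CC/C(C)=C/CO[Si](c2ccccc2)(c2ccccc2)C(C)(C)C)CCC1 | intermediate
10 | triethyl({(3S)-3-methyl-3-[(5E)-7-(tert-butyldiphenylsilyloxy)-5-methylhepta-1,5-dien-2-yl]cyclohex-1-en-1-yl}oxy)silane | CC[Si](CC)(CC)OC1=C[C@@](C)(C(=C)CC/C(C)=C/CO[Si](c2ccccc2)(c2ccccc2)C(C)(C)C)CCC1 | intermediate
11 | but-3-en-2-one | CC(=O)C=C | starting material
12 | (3S)-3-methyl-3-[(5E)-7-(tert-butyldiphenylsilyloxy)-5-methylhepta-1,5-dien-2-yl]-2-(3-oxobutyl)cyclohexan-1-one, both C2 (labdane C5) epimers | CC(=O)CCC1C(=O)CCC[C@]1(C)C(=C)CC/C(C)=C/CO[Si](c2ccccc2)(c2ccccc2)C(C)(C)C | intermediate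
13 | (3S)-3-methyl-2-(3-methylbut-3-en-1-yl)-3-[(5E)-7-(tert-butyldiphenylsilyloxy)-5-methylhepta-1,5-dien-2-yl]cyclohexan-1-one, both C2 (labdane C5) epimers | C=C(C)CCC1C(=O)CCC[C@]1(C)C(=C)CC/C(C)=C/CO[Si](c2ccccc2)(c2ccccc2)C(C)(C)C | intermediate
14 | (10S)-15-(tert-butyldiphenylsilyloxy)-18,19-dinorlabda-8,13E-dien-4-one, cis- and trans-fused C5 epimers | CC(C)(C)[Si](c1ccccc1)(c1ccccc1)OC/C=C(\C)CCC1=C(C)CCC2C(=O)CCC[C@]12C | intermediate
15 | (5R,10S)-15-(tert-butyldiphenylsilyloxy)-18,19-dinorlabda-8,13E-dien-4-one, trans-fused (5α-H, 10β-CH3) | CC(C)(C)[Si](c1ccccc1)(c1ccccc1)OC/C=C(\C)CCC1=C(C)CC[C@H]2C(=O)CCC[C@]12C | intermediate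
16 | 15-(tert-butyldiphenylsilyloxy)-4-(methoxymethylidene)-18,19-dinorlabda-8,13E-diene (5α-H, 10β-CH3), E/Z mixture | CC(C)(C)[Si](c1ccccc1)(c1ccccc1)OC/C=C(\C)CCC1=C(C)CC[C@H]2C(=COC)CCC[C@]12C | intermediate
17 | 15-(tert-butyldiphenylsilyloxy)-4-formyl-18,19-dinorlabda-8,13E-diene (5α-H, 10β-CH3), both C4 epimers | CC(C)(C)[Si](c1ccccc1)(c1ccccc1)OC/C=C(\C)CCC1=C(C)CC[C@H]2C(C=O)CCC[C@]12C | intermediate
18 | potassium enolate of 17 (C4=CH–OK) | CC(C)(C)[Si](c1ccccc1)(c1ccccc1)OC/C=C(\C)CCC1=C(C)CC[C@H]2C(=C[O-])CCC[C@]12C.[K+] | intermediate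
19 | (4S,5R,10S)-15-(tert-butyldiphenylsilyloxy)labda-8,13E-dien-19-al (18-CH3 α, 19-CHO β) | CC(C)(C)[Si](c1ccccc1)(c1ccccc1)OC/C=C(\C)CCC1=C(C)CC[C@H]2[C@@](C)(C=O)CCC[C@]12C | intermediate
20 | (4S,5R,10S)-15-hydroxylabda-8,13E-dien-19-al | OC/C=C(\C)CCC1=C(C)CC[C@H]2[C@@](C)(C=O)CCC[C@]12C | intermediate
21 | (4S,5R,10S)-19-oxolabda-8,13E-dien-15-yl acetate | CC(=O)OC/C=C(\C)CCC1=C(C)CC[C@H]2[C@@](C)(C=O)CCC[C@]12C | intermediate
22 | (4S,5R,10S)-15-acetoxylabda-8,13E-dien-19-oic acid, (1S,4aS,8aR)-5-[(3E)-5-acetoxy-3-methylpent-3-en-1-yl]-1,4a,6-trimethyl-1,2,3,4,4a,7,8,8a-octahydronaphthalene-1-carboxylic acid | CC(=O)OC/C=C(\C)CCC1=C(C)CC[C@H]2[C@@](C)(C(=O)O)CCC[C@]12C | target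

**Count**
Total steps: 14. Longest linear sequence: 14 steps (1 → 22); 7 and 11 enter at steps 5 and 6.

**Steps most likely to fail**

Step 8. The ruthenium carbene may decay before it loads on a 1,1-disubstituted olefin and engages the neopentyl C9 methylidene, so the closure could stall. The fallback sets out from 12. A Wittig reaction of the methyl ketone with the ylide from (hex-5-en-1-yl)triphenylphosphonium bromide and NaN(SiMe3)2 (THF, −78 °C) would give the relay triene ketone F1. Its terminal vinyl group takes up ruthenium quickly; extrusion of cyclopentene then delivers the carbene directly onto C8, from where it closes onto C9. The same silica plug and NaOMe treatment follow, and the route is rejoined at 15 (through 14).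

Step 6. Carbon–carbon bond formation at the congested C5 may be slower than protodesilylation of 10 or polymerisation of 11. The fallback sets out from 10. MeLi (THF, 0 °C) would release the regiodefined lithium enolate F2. This is added to 3-(trimethylsilyl)but-3-en-2-one at −78 °C (anionic Michael addition to an α-silyl enone, the classical acceptor for hindered enolates) to give the α-silyl diketone F3. Protodesilylation with dilute HCl in THF returns to the route at 12.

Step 11. O-alkylation of the aldehyde enolate or attack of iodomethane on the β face would erode the C4 centre. The fallback sets out from 17 and uses an ester enolate. Oxidation with NaClO2 gives the acid F4. Esterification with 2-(trimethylsilyl)ethanol (EDC·HCl, DMAP) gives the ester F5. LiN(i-Pr)2 then MeI (THF, −78 °C) methylates the ester enolate on the α face to give the C4-methylated ester F6. Bu4NF removes both silicon groups to give the hydroxy acid F7, and Ac2O–pyridine acetylates O15, coming back to the route at 22.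

**Further compounds**
F1 | step 8 | (3S)-3-methyl-2-(3-methylnona-3,8-dien-1-yl)-3-[(5E)-7-(tert-butyldiphenylsilyloxy)-5-methylhepta-1,5-dien-2-yl]cyclohexan-1-one, C5 epimers, E/Z mixture | C=CCCCC=C(C)CCC1C(=O)CCC[C@]1(C)C(=C)CC/C(C)=C/CO[Si](c2ccccc2)(c2ccccc2)C(C)(C)C
F2 | step 6 | lithium enolate (O on C4, C4=C5) corresponding to 10 | [Li+].[O-]C1=C[C@@](C)(C(=C)CC/C(C)=C/CO[Si](c2ccccc2)(c2ccccc2)C(C)(C)C)CCC1
F3 | step 6 | (3S)-3-methyl-3-[(5E)-7-(tert-butyldiphenylsilyloxy)-5-methylhepta-1,5-dien-2-yl]-2-[3-oxo-2-(trimethylsilyl)butyl]cyclohexan-1-one, epimer mixture | CC(=O)C(CC1C(=O)CCC[C@]1(C)C(=C)CC/C(C)=C/CO[Si](c2ccccc2)(c2ccccc2)C(C)(C)C)[Si](C)(C)C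
F4 | step 11 | 15-(tert-butyldiphenylsilyloxy)-4-carboxy-18,19-dinorlabda-8,13E-diene (5α-H, 10β-CH3), C4 epimers | CC(C)(C)[Si](c1ccccc1)(c1ccccc1)OC/C=C(\C)CCC1=C(C)CC[C@H]2C(C(=O)O)CCC[C@]12C
F5 | step 11 | 2-(trimethylsilyl)ethyl ester of F4 | CC(C)(C)[Si](c1ccccc1)(c1ccccc1)OC/C=C(\C)CCC1=C(C)CC[C@H]2C(C(=O)OCC[Si](C)(C)C)CCC[C@]12C
F6 | step 11 | 2-(trimethylsilyl)ethyl (4S,5R,10S)-15-(tert-butyldiphenylsilyloxy)labda-8,13E-dien-19-oate | CC(C)(C)[Si](c1ccccc1)(c1ccccc1)OC/C=C(\C)CCC1=C(C)CC[C@H]2[C@@](C)(C(=O)OCC[Si](C)(C)C)CCC[C@]12C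
F7 | step 11 | (4S,5R,10S)-15-hydroxylabda-8,13E-dien-19-oic acid | OC/C=C(\C)CCC1=C(C)CC[C@H]2[C@@](C)(C(=O)O)CCC[C@]12C
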